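The numbers of this flask are made up; the run is a simulation.

There were 4 questions, 3 of amount and one of order, on the D that the X gave in ash, elm and oak.

| setting | ash | elm | oak |
|---|---|---|---|
| X | 0.30 M (fed, over 7.50 h) | 0.30 M | 0.30 M |
| E | 0.300 M | 0.300 M | 0.300 M |
| J | 0.48 mM | 0.48 mM | 0.48 mM |
| time | 15 h | 15 h |  |
| remark | all but X at the start; X goes in evenly over 7.50 h, the run ends at 15 h | everything together in a closed stirred flask, run for 15 h | one stirred flow tank at steady state, fed with the mixture as stated, mean residence time 15 h |

    X + J → X.J (k1 = 1.7 M⁻¹ s⁻¹)
    X.J ⇌ L (K2 = 0.91, k2 = 0.21 s⁻¹)
    L → J + D (k3 = 0.10 s⁻¹)
    J → G (k4 = 7.5 × 10⁻⁵ s⁻¹)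
    X + E → X.E (k5 = 8.1 × 10⁻⁵ M⁻¹ s⁻¹)

- the stated concentrations are those of everything mixed, before any reaction; amounts are the same in each set-up
- the feed brings no volume worth counting
- run time (ash): 15 h

1. order of the set-ups by the amount of D at the outlet or at the end, in percent of the X put in, highest first (ash / elm / oak)
2. amount of D at the outlet or at the end, in percent of the X put in, ash
3. amount of D at the outlet or at the end, in percent of the X put in, elm
4. amount of D at the outlet or at the end, in percent of the X put in, oak

I took elm first and asked which constants its D leans on. While X stands far above the level that half-saturates J, D forms at a steady top rate, the turnover constant times the J charged, with J resting as X.J and L (its resting state). X.E meanwhile forms at a pseudo-first-order constant, the side constant times E, times X. Integrating gives a share of X into D equal to the logarithm of one plus s, divided by s, where s is the side rate at the charge over the top rate. The turnover constant is the last step's constant times the share of bound J standing as L, 0.0388 s⁻¹. A factor of 2 against me in the side constant, in E, or the other way in the turnover constant or J, cost 11 percentage points, so those had to be known well. The binding constant mattered less, since it enters through the half-saturation level 0.0228 M, far below the charge of X, which left 7.08% of J free at the charge. The loss of J mattered less too: at that free share it came to 8.54% of J over the working time.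

Then came the number. The clearing time, the charge of X divided by the top rate, was 4.47 h, shorter than the 7.9 h half-life of X by the side step alone in elm. Multiplied by the pseudo-first-order constant it gave s = 0.391, and with E and J held at their charges elm's D came to 84.4%. My reckoning went no further.

The forecast put ash > elm > oak, with 86.2% for ash, 83.2% for elm and 75.9% for oak, holding of ash that “Low X keeps the side reaction small”.

The simulation gave ash > elm > oak, with 86.3% in ash, 82.9% in elm and 75.9% in oak, so elm stood 1.5 points under my reckoning. In ash the highest X read 0.0796 M, which at the clearing pace, reckoned with full J, takes 1.19 h, less than the 7.50 h between the end of dosing and the end of the run. Ash had come to rest: left ten times as long, until 150 h, it gave 86.5%, a change of 0.20 points.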